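The flavonol is disconnected at the O1–C2 bond of the pyranone ring C: C2 (bearing O1) and the neighbouring hydroxylated C3, both conjugated to the C4 ketone, are treated as the two carbons of an ynone alkyne. In one operation ICl should close ring C by 6-endo-dig attack of an ortho benzyloxy oxygen on the activated alkyne, expel that benzyl group as benzyl chloride and leave iodine on C3 as the handle for the hydroxyl. The precursor is a 2,4,6-tris(benzyloxy)phenyl ynone whose alkyne terminus carries the (3R)-3-benzyloxy-2,2-dimethylchroman-6-yl unit; its stereocentre comes from a Jacobsen–Katsuki epoxidation, and a single hydrogenolysis finishes.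

Key step: step 11

Remark on the chemistry: the chroman hydroxyl is carried as a benzyl ether, so that all protecting groups fall in one final hydrogenolysis. The carbinol carbon made in the acetylide addition is formed as both epimers, which is immaterial because the next step oxidises it to the ketone.

Step 1
Reactants: 1 4-bromophenol; 2 3-chloro-3-methylbut-1-yne
Product: 3 1-bromo-4-[(2-methylbut-3-yn-2-yl)oxy]benzene
Conditions: DBU, CuCl2·2H2O (cat.), MeCN, 0 °C → rt
Reagents that add atoms: none
Why: Copper-catalysed propargylic substitution (O-alkylation of the phenoxide by the tertiary propargylic chloride through a copper acetylide) is the standard entry to aryl 1,1-dimethylpropargyl ethers and avoids a sluggish SN2 reaction at a tertiary carbon.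

Step 2
Reactants: 3 1-bromo-4-[(2-methylbut-3-yn-2-yl)oxy]benzene
Product: 6 6-bromo-2,2-dimethyl-2H-chromene, via allenylphenol 4 (not isolated), via ortho-quinone methide 5 (not isolated)
Conditions: PhNEt2, 190 °C
Reagents that add atoms: none
Why: An aromatic propargyl Claisen rearrangement gives the ortho-allenylphenol, and a 1,5-hydrogen shift followed by oxa-6π electrocyclisation then closes the 2,2-dimethylchromene in one thermal cascade, the para bromine making both ortho positions equivalent.

Step 3
Reactants: 6 6-bromo-2,2-dimethyl-2H-chromene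
Product: 7 (3R,4R)-6-bromo-3,4-epoxy-2,2-dimethylchroman
Conditions: (R,R)-Mn(salen)Cl {chloro[(R,R)-N,N'-bis(3,5-di-tert-butylsalicylidene)cyclohexane-1,2-diaminato]manganese, trivalent manganese} (cat.), aq. NaOCl (pH 11.3), 4-phenylpyridine N-oxide (cat.), CH2Cl2, 0 °C
Reagents that add atoms: sodium hypochlorite, [Na+].[O-]Cl
Why: Jacobsen–Katsuki epoxidation, for which cis-configured 2,2-dimethylchromenes are privileged substrates, should transfer oxygen to one face of the C3=C4 bond under control of the (R,R)-salen ligand and so set C3 (and the transient C4 centre) as the (3R,4R)-epoxide, by analogy with the known sense of induction for chromenes and indene.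

Step 4
Reactants: 7 (3R,4R)-6-bromo-3,4-epoxy-2,2-dimethylchroman
Product: 8 (3R)-6-bromo-2,2-dimethylchroman-3-ol
Conditions: LiAlH4, THF, 0 °C; then H2O, aq. NaOH
Reagents that add atoms: none
Why: Reductive epoxide opening by SN2 hydride attack at the benzylic C4, which is activated and far less hindered than C3 next to the quaternary C2, leaves the C3–O bond untouched so that the (3R) configuration is retained, while the aryl bromide should survive short exposure at 0 °C.

Step 5
Reactants: 8 (3R)-6-bromo-2,2-dimethylchroman-3-ol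
Product: 9 (3R)-3-(benzyloxy)-6-bromo-2,2-dimethylchroman
Conditions: NaH, BnBr, Bu4NI (cat.), DMF, 0 °C → rt
Reagents that add atoms: benzyl bromide, BrCc1ccccc1
Why: Williamson etherification of the sodium alkoxide masks the hindered secondary alcohol as a benzyl ether that is inert to the later organometallic, oxidative and electrophilic steps and is removed together with the phenol protecting groups at the end.

Step 6
Reactants: 9 (3R)-3-(benzyloxy)-6-bromo-2,2-dimethylchroman; 10 trimethylsilylacetylene
Product: 11 {[(3R)-3-(benzyloxy)-2,2-dimethylchroman-6-yl]ethynyl}trimethylsilane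
Conditions: PdCl2(PPh3)2 (cat.), CuI (cat.), Et3N/DMF, 80 °C (sealed tube)
Reagents that add atoms: none
Why: Sonogashira coupling of the aryl bromide installs the two alkyne carbons at C6 of the chroman, the silyl cap preventing double coupling and alkyne homocoupling.

Step 7
Reactants: 11 {[(3R)-3-(benzyloxy)-2,2-dimethylchroman-6-yl]ethynyl}trimethylsilane
Product: 12 (3R)-3-(benzyloxy)-6-ethynyl-2,2-dimethylchroman
Conditions: K2CO3 (cat.), MeOH/THF, rt
Reagents that add atoms: none
Why: Carbonate-catalysed methanolysis of the alkynyl C–Si bond (protodesilylation) frees the terminal alkyne without affecting the benzyl ether.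

Step 8
Reactants: 13 2,4,6-trihydroxybenzaldehyde
Product: 14 2,4,6-tris(benzyloxy)benzaldehyde
Conditions: BnBr, K2CO3, DMF, 60 °C
Reagents that add atoms: benzyl bromide, BrCc1ccccc1
Why: Threefold Williamson O-benzylation should prevail over C-benzylation because the formyl group lowers the nucleophilicity of the ring carbons of the phloroglucinol core.

Step 9
Reactants: 12 (3R)-3-(benzyloxy)-6-ethynyl-2,2-dimethylchroman; 14 2,4,6-tris(benzyloxy)benzaldehyde
Product: 16 1-[2,4,6-tris(benzyloxy)phenyl]-3-[(3R)-3-(benzyloxy)-2,2-dimethylchroman-6-yl]prop-2-yn-1-ol (both epimers at the carbinol carbon), via lithium acetylide 15 (not isolated)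
Conditions: n-BuLi, THF, −78 °C; then 14, −78 → 0 °C; aq. NH4Cl; crude product used directly
Reagents that add atoms: none
Why: 1,2-Addition of a lithium acetylide to an aromatic aldehyde is reliable even for a di-ortho-substituted aldehyde, and the new carbinol centre needs no control because it is oxidised in the next step.

Step 10
Reactants: 16 1-[2,4,6-tris(benzyloxy)phenyl]-3-[(3R)-3-(benzyloxy)-2,2-dimethylchroman-6-yl]prop-2-yn-1-ol
Product: 17 1-[2,4,6-tris(benzyloxy)phenyl]-3-[(3R)-3-(benzyloxy)-2,2-dimethylchroman-6-yl]prop-2-yn-1-one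
Conditions: MnO2, CH2Cl2, rt
Reagents that add atoms: none
Why: MnO2 oxidation of an alcohol that is both propargylic and benzylic is fast, neutral and selective, so the acid-labile carbinol is converted into the stable ynone without touching the benzyl ethers.

Step 11
Reactants: 17 1-[2,4,6-tris(benzyloxy)phenyl]-3-[(3R)-3-(benzyloxy)-2,2-dimethylchroman-6-yl]prop-2-yn-1-one
Product: 19 5,7-bis(benzyloxy)-2-[(3R)-3-(benzyloxy)-2,2-dimethylchroman-6-yl]-3-iodo-4H-chromen-4-one, via O-benzyl chromenylium chloride 18 (not isolated)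
Conditions: ICl (1.2 equiv), CH2Cl2, −78 °C; then aq. Na2S2O3
Reagents that add atoms: iodine monochloride, ClI
Why: ICl delivers electrophilic iodine to the triple bond of the ynone while, anti to it, one of the two equivalent ortho benzyloxy oxygens adds to the alkyne carbon remote from the carbonyl, giving the O-benzyl chromenylium ion 18, from which chloride removes the benzyl group by SN2 attack to release neutral 19. The closest known reaction type is the ICl-induced cyclisation of 2-alkoxyaryl alkynyl ketones to 3-iodochromones, applied here to a benzyl ether, whose O-dealkylation should be at least as easy as that of a methyl ether. Ring C closes by 6-endo-dig O-cyclisation, which forms the O1–C2 bond and places iodine on C3, the carbon that must later carry the hydroxyl. No stereocentre is created, and the (3R) centre of the chroman is remote and unaffected. The step needs 6-endo over 5-exo (aurone-type) closure, which is secured by the polarisation of the ynone and by the cation-stabilising para-alkoxyaryl group on the far alkyne carbon; it also needs alkyne activation to outrun iodination of the electron-rich rings, for which low temperature and near-stoichiometric ICl are chosen.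

Step 12
Reactants: 19 5,7-bis(benzyloxy)-2-[(3R)-3-(benzyloxy)-2,2-dimethylchroman-6-yl]-3-iodo-4H-chromen-4-one
Product: 22 5,7-bis(benzyloxy)-2-[(3R)-3-(benzyloxy)-2,2-dimethylchroman-6-yl]-3-hydroxy-4H-chromen-4-one, via 3-magnesioflavone 20 (not isolated), via dimethyl boronate 21 (not isolated)
Conditions: iPrMgCl·LiCl, THF, −40 °C; B(OMe)3, −40 → 0 °C; then AcOH, 30% H2O2, 0 °C → rt
Reagents that add atoms: hydrogen peroxide, OO
Why: Iodine–magnesium exchange on the electron-poor alkenyl iodide is fast at low temperature, 3-metalated flavones are known to be stable enough to be borylated, and peroxide oxidation of the boronate (1,2-shift of C3 from boron to oxygen) should place the hydroxyl exactly where iodine stood, the weakly acidic medium sparing the flavonol.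

Step 13
Reactants: 22 5,7-bis(benzyloxy)-2-[(3R)-3-(benzyloxy)-2,2-dimethylchroman-6-yl]-3-hydroxy-4H-chromen-4-one
Product: 23 3,5,7-trihydroxy-2-[(3R)-3-hydroxy-2,2-dimethylchroman-6-yl]-4H-chromen-4-one (CNP0411714.1)
Conditions: H2 (1 atm), Pd(OH)2/C (palladium dihydroxide on carbon), THF/MeOH, rt
Reagents that add atoms: none
Why: Catalytic hydrogenolysis cleaves the two aryl benzyl ethers and the alkyl benzyl ether in one operation, while the conjugated C2=C3 bond of the pyranone, the chroman ring and the (3R) carbinol should not react under one atmosphere of hydrogen at room temperature.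

Compound list
1 | 4-bromophenol | Oc1ccc(Br)cc1 | starting material
2 | 3-chloro-3-methylbut-1-yne | CC(C)(Cl)C#C | starting material
3 | 1-bromo-4-[(2-methylbut-3-yn-2-yl)oxy]benzene | CC(C)(C#C)Oc1ccc(Br)cc1 | intermediate
4 | 4-bromo-2-(3-methylbuta-1,2-dien-1-yl)phenol | CC(C)=C=Cc1cc(Br)ccc1O | intermediate
5 | 4-bromo-6-(3-methylbut-2-en-1-ylidene)cyclohexa-2,4-dien-1-one | CC(C)=CC=C1C=C(Br)C=CC1=O | intermediate
6 | 6-bromo-2,2-dimethyl-2H-chromene | CC1(C)C=Cc2cc(Br)ccc2O1 | intermediate
7 | (3R,4R)-6-bromo-3,4-epoxy-2,2-dimethylchroman [(1aR,7bR)-6-bromo-2,2-dimethyl-1a,7b-dihydro-2H-oxireno[2,3-c]chromene] | CC1(C)Oc2ccc(Br)cc2[C@H]2O[C@@H]12 | intermediate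
8 | (3R)-6-bromo-2,2-dimethylchroman-3-ol | CC1(C)Oc2ccc(Br)cc2C[C@H]1O | intermediate
9 | (3R)-3-(benzyloxy)-6-bromo-2,2-dimethylchroman | CC1(C)Oc2ccc(Br)cc2C[C@H]1OCc1ccccc1 | intermediate
10 | trimethylsilylacetylene | C#C[Si](C)(C)C | starting material
11 | {[(3R)-3-(benzyloxy)-2,2-dimethylchroman-6-yl]ethynyl}trimethylsilane | CC1(C)Oc2ccc(C#C[Si](C)(C)C)cc2C[C@H]1OCc1ccccc1 | intermediate
12 | (3R)-3-(benzyloxy)-6-ethynyl-2,2-dimethylchroman | CC1(C)Oc2ccc(C#C)cc2C[C@H]1OCc1ccccc1 | intermediate
13 | 2,4,6-trihydroxybenzaldehyde | O=Cc1c(O)cc(O)cc1O | starting material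
14 | 2,4,6-tris(benzyloxy)benzaldehyde | O=Cc1c(OCc2ccccc2)cc(OCc2ccccc2)cc1OCc1ccccc1 | intermediate
15 | lithium {[(3R)-3-(benzyloxy)-2,2-dimethylchroman-6-yl]ethynide} | CC1(C)Oc2ccc(C#C[Li])cc2C[C@H]1OCc1ccccc1 | intermediate
16 | 1-[2,4,6-tris(benzyloxy)phenyl]-3-[(3R)-3-(benzyloxy)-2,2-dimethylchroman-6-yl]prop-2-yn-1-ol (both epimers at C1 of the propynol) | CC1(C)Oc2ccc(C#CC(O)c3c(OCc4ccccc4)cc(OCc4ccccc4)cc3OCc3ccccc3)cc2C[C@H]1OCc1ccccc1 | intermediate
17 | 1-[2,4,6-tris(benzyloxy)phenyl]-3-[(3R)-3-(benzyloxy)-2,2-dimethylchroman-6-yl]prop-2-yn-1-one | CC1(C)Oc2ccc(C#CC(=O)c3c(OCc4ccccc4)cc(OCc4ccccc4)cc3OCc3ccccc3)cc2C[C@H]1OCc1ccccc1 | intermediate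
18 | 1-benzyl-5,7-bis(benzyloxy)-2-[(3R)-3-(benzyloxy)-2,2-dimethylchroman-6-yl]-3-iodo-4-oxo-4H-chromen-1-ium chloride | CC1(C)Oc2ccc(C3=C(I)C(=O)c4c(OCc5ccccc5)cc(OCc5ccccc5)cc4[O+]3Cc3ccccc3)cc2C[C@H]1OCc1ccccc1.[Cl-] | intermediate
19 | 5,7-bis(benzyloxy)-2-[(3R)-3-(benzyloxy)-2,2-dimethylchroman-6-yl]-3-iodo-4H-chromen-4-one | CC1(C)Oc2ccc(-c3oc4cc(OCc5ccccc5)cc(OCc5ccccc5)c4c(=O)c3I)cc2C[C@H]1OCc1ccccc1 | intermediate
20 | chloro{5,7-bis(benzyloxy)-2-[(3R)-3-(benzyloxy)-2,2-dimethylchroman-6-yl]-4-oxo-4H-chromen-3-yl}magnesium (LiCl complex) | CC1(C)Oc2ccc(-c3oc4cc(OCc5ccccc5)cc(OCc5ccccc5)c4c(=O)c3[Mg]Cl)cc2C[C@H]1OCc1ccccc1 | intermediate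
21 | dimethyl {5,7-bis(benzyloxy)-2-[(3R)-3-(benzyloxy)-2,2-dimethylchroman-6-yl]-4-oxo-4H-chromen-3-yl}boronate | CC1(C)Oc2ccc(-c3oc4cc(OCc5ccccc5)cc(OCc5ccccc5)c4c(=O)c3B(OC)OC)cc2C[C@H]1OCc1ccccc1 | intermediate
22 | 5,7-bis(benzyloxy)-2-[(3R)-3-(benzyloxy)-2,2-dimethylchroman-6-yl]-3-hydroxy-4H-chromen-4-one | CC1(C)Oc2ccc(-c3oc4cc(OCc5ccccc5)cc(OCc5ccccc5)c4c(=O)c3O)cc2C[C@H]1OCc1ccccc1 | intermediate
23 | 3,5,7-trihydroxy-2-[(3R)-3-hydroxy-2,2-dimethylchroman-6-yl]-4H-chromen-4-one (CNP0411714.1) | CC1(C)Oc2ccc(-c3oc4cc(O)cc(O)c4c(=O)c3O)cc2C[C@H]1O | target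

Total step count: 13. Longest linear sequence: 12 steps (steps 1–7 and 9–13); step 8 is a one-step side branch.

Steps most likely to fail

1. Step 11 (key step). Electrophilic iodination of the electron-rich benzenoid rings, or simple addition of ICl across the triple bond, may compete with the oxygen cyclisation, and the benzyl group may be lost from the oxonium ion by transfer to a ring carbon instead of to chloride. The fallback avoids iodine altogether: it sets out from 17 and comes back at 22. Chelation-controlled cleavage of one ortho benzyl ether (MgBr2·OEt2, toluene/Et2O, rt → 60 °C) should give 1-[2,4-bis(benzyloxy)-6-hydroxyphenyl]-3-[(3R)-3-(benzyloxy)-2,2-dimethylchroman-6-yl]prop-2-yn-1-one F1. DMAP-catalysed 6-endo oxa-Michael cyclisation of this ortho-hydroxyaryl ynone (cat. DMAP, DMF, rt) should give 5,7-bis(benzyloxy)-2-[(3R)-3-(benzyloxy)-2,2-dimethylchroman-6-yl]-4H-chromen-4-one F2. Directed deprotonation at C3 (LDA, THF, −78 °C) should give {5,7-bis(benzyloxy)-2-[(3R)-3-(benzyloxy)-2,2-dimethylchroman-6-yl]-4-oxo-4H-chromen-3-yl}lithium F3, which is trapped with B(OMe)3 to give boronate 21 and oxidised (AcOH, H2O2) to 22.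

2. Step 12. The magnesiated flavone may be protonated before it is borylated (net deiodination) or may fragment by opening of ring C to a phenoxide ynone, and the peroxide may over-oxidise the flavonol. The fallback replaces the polar organometallic by palladium catalysis: it sets out from 19 and comes back at 22. Miyaura borylation (B2pin2, PdCl2(dppf) [dichloro(1,1'-bis(diphenylphosphino)ferrocene)palladium], KOAc, dioxane, 80 °C) should give 5,7-bis(benzyloxy)-2-[(3R)-3-(benzyloxy)-2,2-dimethylchroman-6-yl]-3-(4,4,5,5-tetramethyl-1,3,2-dioxaborolan-2-yl)-4H-chromen-4-one F4, which is oxidised with NaBO3·4H2O (THF/H2O, rt) to 22.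

3. Step 9. Addition to the hindered, electron-rich aldehyde may be slow, and the doubly activated carbinol (2,4,6-trialkoxybenzylic and propargylic) may ionise on work-up or chromatography, leading to ether formation or Meyer–Schuster-type rearrangement. The fallback acylates the alkyne instead of adding it to an aldehyde and oxidising: it sets out from 14 (and uses 12) and comes back at 17, bypassing steps 9 and 10. Pinnick oxidation (NaClO2, NaH2PO4, 2-methylbut-2-ene, t-BuOH/H2O) should give 2,4,6-tris(benzyloxy)benzoic acid F5, and (COCl)2 with cat. DMF in CH2Cl2 should give 2,4,6-tris(benzyloxy)benzoyl chloride F6. Acyl Sonogashira coupling of this chloride with alkyne 12 (PdCl2(PPh3)2, CuI, Et3N, THF, rt) should give ynone 17 directly.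

Further compounds
F1 | step 11 | 1-[2,4-bis(benzyloxy)-6-hydroxyphenyl]-3-[(3R)-3-(benzyloxy)-2,2-dimethylchroman-6-yl]prop-2-yn-1-one | CC1(C)Oc2ccc(C#CC(=O)c3c(O)cc(OCc4ccccc4)cc3OCc3ccccc3)cc2C[C@H]1OCc1ccccc1
F2 | step 11 | 5,7-bis(benzyloxy)-2-[(3R)-3-(benzyloxy)-2,2-dimethylchroman-6-yl]-4H-chromen-4-one | CC1(C)Oc2ccc(-c3cc(=O)c4c(OCc5ccccc5)cc(OCc5ccccc5)cc4o3)cc2C[C@H]1OCc1ccccc1
F3 | step 11 | {5,7-bis(benzyloxy)-2-[(3R)-3-(benzyloxy)-2,2-dimethylchroman-6-yl]-4-oxo-4H-chromen-3-yl}lithium | CC1(C)Oc2ccc(-c3oc4cc(OCc5ccccc5)cc(OCc5ccccc5)c4c(=O)c3[Li])cc2C[C@H]1OCc1ccccc1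
F4 | step 12 | 5,7-bis(benzyloxy)-2-[(3R)-3-(benzyloxy)-2,2-dimethylchroman-6-yl]-3-(4,4,5,5-tetramethyl-1,3,2-dioxaborolan-2-yl)-4H-chromen-4-one | CC1(C)Oc2ccc(-c3oc4cc(OCc5ccccc5)cc(OCc5ccccc5)c4c(=O)c3B6OC(C)(C)C(C)(C)O6)cc2C[C@H]1OCc1ccccc1
F5 | step 9 | 2,4,6-tris(benzyloxy)benzoic acid | OC(=O)c1c(OCc2ccccc2)cc(OCc2ccccc2)cc1OCc1ccccc1
F6 | step 9 | 2,4,6-tris(benzyloxy)benzoyl chloride | ClC(=O)c1c(OCc2ccccc2)cc(OCc2ccccc2)cc1OCc1ccccc1
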